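**Plan**

1. Locants (target numbering, kept for all bicyclic compounds): C1 acyl bridgehead, C2 C=O, C3 CH, C4 enol carbon, C5 prenyl bridgehead, C6 CH2, C7 CH(prenyl), C8 Me/homoprenyl carbon, C9 bridging C=O, C10 side-chain C=O. Ring A = C1–C2–C3–C4–C5–C9, ring B = C1–C8–C7–C6–C5–C9.
2. Retrosynthetic cuts, in order: C1–C10 and C5–prenyl at the bridgeheads; the C7 side chain back to C7=CH2 and then C7=O; the two C8–alkyl bonds; last, ring B at C5–C6.
3. Enabling feature: C6 is the only CH2 of ring B, bonded to bridgehead C5 and one carbon from the C9 ketone. This is the pattern left when a carbene carbon (C6) adds across a C5=C9 enol ether and the C6–C9 bond of the donor–acceptor cyclopropane is cut. Stripped of side chains, the diene form of ring A (enol ethers C2=C3 and C9=C5) is mirror-symmetric through C1 and C4, so the addition is a desymmetrisation.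
4. Forward: ring A comes from an anisole ring (Birch reduction); ring B closes in step 4; then C8 (Me, homoprenyl), the C7 enol triflate, the C4 oxygen, C7=CH2 and its hydroboration/coupling, C5 prenyl, C1 acyl, deprotection.
5. Stereochemistry: C1/C5 from the chiral copper carbenoid; C8 from the order of two exo-face alkylations; C7 from exo-face hydroboration; the acyl stereocentre from (R)-2-methylbutanoic acid.

Key step: step 4

Remark: the 4-hydroxy-2-oxo form drawn for the target is taken as one tautomer of the vinylogous acid released in the last step; the (S,S)-ligand is assumed to favour the enol ether leading to the (1R,5S) ketone 8, and its mirror image would be used if the sense proved opposite; CIP descriptors change along the route only through priority changes, not through any change at C1, C5, C7 or C8.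

**Step 1**
Reactants: 1 2-(2,6-dimethoxyphenyl)acetic acid
Product: 2 2-(2,6-dimethoxycyclohexa-2,5-dien-1-yl)acetic acid
Conditions: Li, NH3 (l)/THF, t-BuOH, −78 → −33 °C; NH4Cl; NaH2PO4 work-up (pH 5–6)
Reagents that add atoms: none
Why: Birch reduction, in which the carboxylate is inert and the two methoxy groups direct protonation to the ipso carbon and the carbon para to it, so both enol ethers remain and the 1,4-diene results.

**Step 2**
Reactants: 2 2-(2,6-dimethoxycyclohexa-2,5-dien-1-yl)acetic acid; 3 methyl phenyl sulfone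
Product: 5 1-(2,6-dimethoxycyclohexa-2,5-dien-1-yl)-3-(phenylsulfonyl)propan-2-one, via acyl imidazolide 4 (not isolated)
Conditions: 1,1′-carbonyldiimidazole, THF, rt; then PhSO2CH2Li (from 3 and n-BuLi, 3 equiv), THF, −78 → −20 °C; NH4Cl (aq)
Reagents that add atoms: none
Why: Claisen-type C-acylation of a sulfonyl carbanion by an acyl imidazolide, run without acid so that the enol ethers survive, the excess carbanion deprotonating the β-keto sulfone and so preventing double addition.

**Step 3**
Reactants: 5 1-(2,6-dimethoxycyclohexa-2,5-dien-1-yl)-3-(phenylsulfonyl)propan-2-one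
Product: 6 1-diazo-3-(2,6-dimethoxycyclohexa-2,5-dien-1-yl)-1-(phenylsulfonyl)propan-2-one
Conditions: 4-acetamidobenzenesulfonyl azide, Et3N, MeCN, 0 °C → rt
Reagents that add atoms: 4-acetamidobenzenesulfonyl azide, CC(=O)Nc1ccc(cc1)S(=O)(=O)N=[N+]=[N-]
Why: Regitz diazo transfer to the doubly activated methylene of a β-keto sulfone, which needs only a tertiary amine as base.

**Step 4**
Reactants: 6 1-diazo-3-(2,6-dimethoxycyclohexa-2,5-dien-1-yl)-1-(phenylsulfonyl)propan-2-one
Product: 8 (1R,5S)-2-methoxy-6-(phenylsulfonyl)bicyclo[3.3.1]non-2-ene-7,9-dione, via methoxycyclopropane 7 (not isolated)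
Conditions: (CuOTf)2·C6H6 (5 mol %, monovalent copper), 2,2′-(propane-2,2-diyl)bis[(4S)-4-isopropyl-4,5-dihydrooxazole] (12 mol %), toluene, 50 °C; then THF–H2O, pyridinium p-toluenesulfonate/pyridine buffer, rt
Reagents that add atoms: water, O
Why: Loss of N2 gives a copper carbenoid at C6 that adds to the C5=C9 enol ether in an intramolecular [2+1] cyclopropanation, forming C5–C6 and C6–C9; the closest known reaction is the copper–bis(oxazoline) cyclopropanation of α-diazo-β-keto sulfones onto cyclohexa-1,4-dienes. With respect to that double bond the five-membered ring C6–C7–C8–C1–C9 of 7 closes 5-exo and the six-membered ring B (C1–C8–C7–C6–C5–C9) closes 6-endo, both necessarily cis-fused. C1 and C5 become stereocentres because the chiral carbenoid distinguishes the two enantiotopic enol ethers flanking C1, while C6 of 8 is a labile α-sulfonyl ketone carbon carried as its epimer mixture. In 7 the C6–C9 bond carries the methoxy donor on C9 and both acceptors (ketone and sulfone) on C6, so it ionises far more readily than C5–C6 or C5–C9; water adds to the oxocarbenium ion, methanol is lost and the carbanion is protonated, leaving ring B closed through C5–C6 (donor–acceptor cyclopropane solvolysis). The step needs selection between enantiotopic alkenes (ligand), cleavage of C6–C9 only (push–pull substitution) and survival of the C2=C3 enol ether, which the weakly acidic buffer should secure because that group reacts only by slow protonation on carbon. The sulfonyl group is the added activating element: it is the substituent for which this carbenoid class gives its highest enantioselectivity, it allows opening without strong acid, and it later steers base chemistry to C8.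

**Step 5**
Reactants: 8 (1R,5S)-2-methoxy-6-(phenylsulfonyl)bicyclo[3.3.1]non-2-ene-7,9-dione
Product: 9 (1R,5S)-2-methoxy-8-methyl-6-(phenylsulfonyl)bicyclo[3.3.1]non-2-ene-7,9-dione
Conditions: LiN(i-Pr)2 (2.2 equiv), THF, −78 → −40 °C; MeI (1.0 equiv), −78 °C; AcOH quench
Reagents that add atoms: iodomethane, CI
Why: γ-Alkylation of a β-keto sulfone dianion, in which the first equivalent of base sits on the acidic C6–H, the second can only generate the C7=C8 enolate, and this more basic terminus is methylated while C6 stays protected as its anion (the C8 configuration is irrelevant because the centre is planarised again in step 7).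

**Step 6**
Reactants: 10 5-bromo-2-methylpent-2-ene
Product: 11 5-iodo-2-methylpent-2-ene
Conditions: NaI, acetone, reflux
Reagents that add atoms: sodium iodide, [Na+].[I-]
Why: Finkelstein halide exchange driven by precipitation of NaBr, giving the more reactive iodide for the quaternisation.

**Step 7**
Reactants: 9 (1R,5S)-2-methoxy-8-methyl-6-(phenylsulfonyl)bicyclo[3.3.1]non-2-ene-7,9-dione; 11 5-iodo-2-methylpent-2-ene
Product: 12 (1R,5S,8S)-2-methoxy-8-methyl-8-(4-methylpent-3-en-1-yl)-6-(phenylsulfonyl)bicyclo[3.3.1]non-2-ene-7,9-dione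
Conditions: LiN(i-Pr)2 (2.3 equiv), THF–DMPU, −78 → −20 °C; 11, −40 → 0 °C
Reagents that add atoms: none
Why: Second γ-alkylation of the dianion, now forming the quaternary carbon, in which the iodide approaches the C7=C8 enolate axially on the face of ring B opposite the C2–C3–C4 bridge (the other face is covered by ring A), so the group introduced last, homoprenyl, ends anti to C2 and the methyl group syn, as in the target.

**Step 8**
Reactants: 12 (1R,5S,8S)-2-methoxy-8-methyl-8-(4-methylpent-3-en-1-yl)-6-(phenylsulfonyl)bicyclo[3.3.1]non-2-ene-7,9-dione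
Product: 13 (1R,5R,8S)-2-methoxy-8-methyl-8-(4-methylpent-3-en-1-yl)bicyclo[3.3.1]non-2-ene-7,9-dione
Conditions: SmI2 (3 equiv), THF–MeOH, −78 °C
Reagents that add atoms: none
Why: Single-electron reductive cleavage of the C–S bond of a β-keto sulfone by SmI2, which at −78 °C should be much faster than reduction of the two unconjugated ketones and leaves the alkene and enol ether untouched.

**Step 9**
Reactants: 13 (1R,5R,8S)-2-methoxy-8-methyl-8-(4-methylpent-3-en-1-yl)bicyclo[3.3.1]non-2-ene-7,9-dione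
Product: 14 (1R,5R,8S)-2-methoxy-8-methyl-8-(4-methylpent-3-en-1-yl)-9-oxobicyclo[3.3.1]nona-2,6-dien-7-yl trifluoromethanesulfonate
Conditions: KN(SiMe3)2, THF, −78 °C; PhNTf2, −78 → 0 °C
Reagents that add atoms: N-phenylbis(trifluoromethanesulfonimide), O=S(=O)(N(c1ccccc1)S(=O)(=O)C(F)(F)F)C(F)(F)F
Why: Kinetic enolisation and O-sulfonylation, in which only C6 carries enolisable hydrogens (C8 is quaternary and C9 has only bridgehead neighbours), so the enol triflate forms at C7 alone and this carbonyl is told apart from C9 without any nucleophile.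

**Step 10**
Reactants: 14 (1R,5R,8S)-2-methoxy-8-methyl-8-(4-methylpent-3-en-1-yl)-9-oxobicyclo[3.3.1]nona-2,6-dien-7-yl trifluoromethanesulfonate
Product: 16 (1R,5S,8S)-2-methoxy-8-methyl-8-(4-methylpent-3-en-1-yl)-4,9-dioxobicyclo[3.3.1]nona-2,6-dien-7-yl trifluoromethanesulfonate, via allylic tert-butyl peroxide 15 (not isolated)
Conditions: PhI(OAc)2, t-BuOOH, K2CO3, EtOAc, −20 °C
Reagents that add atoms: tert-butyl hydroperoxide, CC(C)(C)OO
Why: Radical allylic oxidation by the t-BuOO radical generated from PhI(OAc)2 and t-BuOOH, in which the C4–H bonds next to the electron-rich enol ether are abstracted most readily, the allyl radical is trapped at C4 and the peroxide collapses to the ketone (Kornblum–DeLaMare), a combination known to turn cyclic enol ethers into vinylogous esters in the presence of trisubstituted alkenes.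

**Step 11**
Reactants: 16 (1R,5S,8S)-2-methoxy-8-methyl-8-(4-methylpent-3-en-1-yl)-4,9-dioxobicyclo[3.3.1]nona-2,6-dien-7-yl trifluoromethanesulfonate
Product: 17 (1R,5S,8S)-2-methoxy-8-methyl-8-(4-methylpent-3-en-1-yl)-7-[(trimethylsilyl)methyl]bicyclo[3.3.1]nona-2,6-diene-4,9-dione
Conditions: Me3SiCH2MgCl, ZnCl2, THF, 0 °C (gives Me3SiCH2ZnCl); then Pd(PPh3)4 (5 mol %, zerovalent palladium), LiCl, THF, 50 °C
Reagents that add atoms: (trimethylsilyl)methylmagnesium chloride, C[Si](C)(C)C[Mg]Cl
Why: Negishi coupling of an enol triflate with an alkylzinc reagent lacking β-hydrogens, the organozinc being too unreactive to add to the C9 ketone or the vinylogous ester, so carbon is attached to C7 without nucleophilic attack on the competing C9 carbonyl.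

**Step 12**
Reactants: 17 (1R,5S,8S)-2-methoxy-8-methyl-8-(4-methylpent-3-en-1-yl)-7-[(trimethylsilyl)methyl]bicyclo[3.3.1]nona-2,6-diene-4,9-dione
Product: 18 (1R,5S,8S)-2-methoxy-8-methyl-7-methylidene-8-(4-methylpent-3-en-1-yl)bicyclo[3.3.1]non-2-ene-4,9-dione
Conditions: CF3CO2H, CH2Cl2, −20 → 0 °C; NaHCO3 (aq)
Reagents that add atoms: none
Why: SE2′ protodesilylation of an allylsilane, in which the proton adds at C6 and silicon leaves from the exocyclic carbon so that the double bond moves regiospecifically to C7=CH2, the allylsilane being far more nucleophilic than the trisubstituted side-chain alkene and the vinylogous ester being stable to anhydrous acid.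

**Step 13**
Reactants: 18 (1R,5S,8S)-2-methoxy-8-methyl-7-methylidene-8-(4-methylpent-3-en-1-yl)bicyclo[3.3.1]non-2-ene-4,9-dione; 19 1-bromo-2-methylprop-1-ene
Product: 21 (1R,5S,7S,8R)-2-methoxy-8-methyl-7-(3-methylbut-2-en-1-yl)-8-(4-methylpent-3-en-1-yl)bicyclo[3.3.1]non-2-ene-4,9-dione, via alkylborane 20 (not isolated)
Conditions: 9-BBN, THF, rt; then 19, PdCl2(dppf) (5 mol %, divalent palladium precatalyst), AsPh3, Cs2CO3, DMF–H2O, rt
Reagents that add atoms: none
Why: Hydroboration with 9-BBN followed by B-alkyl Suzuki–Miyaura coupling, in which the bulky borane reacts with the 1,1-disubstituted alkene much faster than with the trisubstituted one and adds from the exo face of ring B (the endo face lies over ring A), so hydrogen reaches C7 from outside, on the side of the C8 homoprenyl group, and the CH2B arm that becomes the prenyl group points endo, cis to the C8 methyl group as in the target.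

**Step 14**
Reactants: 21 (1R,5S,7S,8R)-2-methoxy-8-methyl-7-(3-methylbut-2-en-1-yl)-8-(4-methylpent-3-en-1-yl)bicyclo[3.3.1]non-2-ene-4,9-dione; 22 prenyl bromide (1-bromo-3-methylbut-2-ene)
Product: 23 (1R,5S,7S,8R)-2-methoxy-8-methyl-5,7-bis(3-methylbut-2-en-1-yl)-8-(4-methylpent-3-en-1-yl)bicyclo[3.3.1]non-2-ene-4,9-dione
Conditions: LiN(i-Pr)2, THF, −78 °C; 22, −78 → −40 °C
Reagents that add atoms: none
Why: Bridgehead deprotonation and alkylation, in which C5–H is the only hydrogen flanked by two carbonyl groups (C4 and C9) and the pyramidal carbanion is alkylated by the allylic bromide with retention, as established for 2-methoxybicyclo[3.3.1]non-2-ene-4,9-diones.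

**Step 15**
Reactants: 23 (1R,5S,7S,8R)-2-methoxy-8-methyl-5,7-bis(3-methylbut-2-en-1-yl)-8-(4-methylpent-3-en-1-yl)bicyclo[3.3.1]non-2-ene-4,9-dione
Product: 24 (1R,5R,7S,8R)-2-methoxy-8-methyl-5,7-bis(3-methylbut-2-en-1-yl)-8-(4-methylpent-3-en-1-yl)-3-(trimethylsilyl)bicyclo[3.3.1]non-2-ene-4,9-dione
Conditions: Me3SiCl, LiN(i-Pr)2, THF, −78 °C (in situ quench)
Reagents that add atoms: chlorotrimethylsilane, C[Si](C)(C)Cl
Why: Metalation with in situ silyl quench, in which, once C5 is quaternary, the most acidic hydrogen is the vinylic C3–H of the vinylogous ester, and silylating it blocks this position for the next metalation.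

**Step 16**
Reactants: 25 (R)-2-methylbutanoic acid
Product: 26 (R)-2-methylbutanoyl chloride
Conditions: (COCl)2, DMF (cat.), CH2Cl2, 0 °C → rt; volatiles removed
Reagents that add atoms: oxalyl chloride, O=C(Cl)C(Cl)=O
Why: Vilsmeier-type conversion of the acid into its chloride under base-free conditions, which does not touch the α-stereocentre.

**Step 17**
Reactants: 24 (1R,5R,7S,8R)-2-methoxy-8-methyl-5,7-bis(3-methylbut-2-en-1-yl)-8-(4-methylpent-3-en-1-yl)-3-(trimethylsilyl)bicyclo[3.3.1]non-2-ene-4,9-dione; 26 (R)-2-methylbutanoyl chloride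
Product: 27 (1R,5R,7S,8R)-2-methoxy-8-methyl-1-[(2R)-2-methylbutanoyl]-5,7-bis(3-methylbut-2-en-1-yl)-8-(4-methylpent-3-en-1-yl)-3-(trimethylsilyl)bicyclo[3.3.1]non-2-ene-4,9-dione
Conditions: lithium 2,2,6,6-tetramethylpiperidide (from the amine and n-BuLi), THF, −78 → −40 °C; 26, −78 °C; AcOH quench
Reagents that add atoms: none
Why: Bridgehead metalation at C1, the last acidic position (α to C9 and vinylogous to C4), followed by C-acylation with the acid chloride at low temperature, the bridgehead keeping its configuration and the side-chain stereocentre being brought in intact from 25.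

**Step 18**
Reactants: 27 (1R,5R,7S,8R)-2-methoxy-8-methyl-1-[(2R)-2-methylbutanoyl]-5,7-bis(3-methylbut-2-en-1-yl)-8-(4-methylpent-3-en-1-yl)-3-(trimethylsilyl)bicyclo[3.3.1]non-2-ene-4,9-dione
Product: 28 (1R,5S,7S,8R)-2-methoxy-8-methyl-1-[(2R)-2-methylbutanoyl]-5,7-bis(3-methylbut-2-en-1-yl)-8-(4-methylpent-3-en-1-yl)bicyclo[3.3.1]non-2-ene-4,9-dione
Conditions: Bu4NF, AcOH, THF, 0 °C
Reagents that add atoms: none
Why: Fluoride-induced protodesilylation of the α-silyl enone carbon, buffered with acetic acid to avoid retro-Claisen cleavage of the new β-tricarbonyl unit.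

**Step 19**
Reactants: 28 (1R,5S,7S,8R)-2-methoxy-8-methyl-1-[(2R)-2-methylbutanoyl]-5,7-bis(3-methylbut-2-en-1-yl)-8-(4-methylpent-3-en-1-yl)bicyclo[3.3.1]non-2-ene-4,9-dione
Product: 29 (1S,5S,7S,8R)-4-hydroxy-8-methyl-1-[(2R)-2-methylbutanoyl]-5,7-bis(3-methylbut-2-en-1-yl)-8-(4-methylpent-3-en-1-yl)bicyclo[3.3.1]non-3-ene-2,9-dione
Conditions: LiCl, DMSO, 120 °C; dilute HCl work-up
Reagents that add atoms: none
Why: SN2 demethylation of the vinylogous methyl ester by chloride in a dipolar aprotic solvent (Krapcho-type), close to neutral so that neither the acyl stereocentre nor the β-tricarbonyl array is endangered, acidification then giving the enol.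

**Compound list**

1 | 2-(2,6-dimethoxyphenyl)acetic acid | COc1cccc(OC)c1CC(=O)O | starting material
2 | 2-(2,6-dimethoxycyclohexa-2,5-dien-1-yl)acetic acid | COC1=CCC=C(OC)C1CC(=O)O | intermediate
3 | methyl phenyl sulfone | CS(=O)(=O)c1ccccc1 | starting material
4 | 1-[(2,6-dimethoxycyclohexa-2,5-dien-1-yl)acetyl]-1H-imidazole (acyl imidazolide, not isolated) | COC1=CCC=C(OC)C1CC(=O)n1ccnc1 | intermediate
5 | 1-(2,6-dimethoxycyclohexa-2,5-dien-1-yl)-3-(phenylsulfonyl)propan-2-one | COC1=CCC=C(OC)C1CC(=O)CS(=O)(=O)c1ccccc1 | intermediate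
6 | 1-diazo-3-(2,6-dimethoxycyclohexa-2,5-dien-1-yl)-1-(phenylsulfonyl)propan-2-one | COC1=CCC=C(OC)C1CC(=O)C(=[N+]=[N-])S(=O)(=O)c1ccccc1 | intermediate
7 | (1R,5S,6R,9S)-2,9-dimethoxy-6-(phenylsulfonyl)tricyclo[3.3.1.0(6,9)]non-2-en-7-one (cis-fused cyclopropane C5–C6–C9, not isolated) | CO[C@@]12[C@H]3C(OC)=CC[C@@H]1[C@]2(S(=O)(=O)c4ccccc4)C(=O)C3 | intermediate
8 | (1R,5S)-2-methoxy-6-(phenylsulfonyl)bicyclo[3.3.1]non-2-ene-7,9-dione (C6 epimers) | [C@H]12C(OC)=CC[C@H](C(C(=O)C1)S(=O)(=O)c3ccccc3)C2=O | intermediate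
9 | (1R,5S)-2-methoxy-8-methyl-6-(phenylsulfonyl)bicyclo[3.3.1]non-2-ene-7,9-dione (C6 and C8 epimers) | [C@H]12C(OC)=CC[C@H](C(C(=O)C1C)S(=O)(=O)c3ccccc3)C2=O | intermediate
10 | 5-bromo-2-methylpent-2-ene | CC(C)=CCCBr | starting material
11 | 5-iodo-2-methylpent-2-ene | CC(C)=CCCI | intermediate
12 | (1R,5S,8S)-2-methoxy-8-methyl-8-(4-methylpent-3-en-1-yl)-6-(phenylsulfonyl)bicyclo[3.3.1]non-2-ene-7,9-dione (C6 epimers; homoprenyl anti to C2) | [C@H]12C(OC)=CC[C@H](C(C(=O)[C@@]1(C)CCC=C(C)C)S(=O)(=O)c3ccccc3)C2=O | intermediate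
13 | (1R,5R,8S)-2-methoxy-8-methyl-8-(4-methylpent-3-en-1-yl)bicyclo[3.3.1]non-2-ene-7,9-dione | [C@H]12C(OC)=CC[C@H](CC(=O)[C@@]1(C)CCC=C(C)C)C2=O | intermediate
14 | (1R,5R,8S)-2-methoxy-8-methyl-8-(4-methylpent-3-en-1-yl)-9-oxobicyclo[3.3.1]nona-2,6-dien-7-yl trifluoromethanesulfonate | [C@H]12C(OC)=CC[C@H](C=C(OS(=O)(=O)C(F)(F)F)[C@@]1(C)CCC=C(C)C)C2=O | intermediate
15 | (1R,5S,8S)-4-(tert-butylperoxy)-2-methoxy-8-methyl-8-(4-methylpent-3-en-1-yl)-9-oxobicyclo[3.3.1]nona-2,6-dien-7-yl trifluoromethanesulfonate (either C4 epimer, not isolated) | [C@H]12C(OC)=CC(OOC(C)(C)C)[C@H](C=C(OS(=O)(=O)C(F)(F)F)[C@@]1(C)CCC=C(C)C)C2=O | intermediate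
16 | (1R,5S,8S)-2-methoxy-8-methyl-8-(4-methylpent-3-en-1-yl)-4,9-dioxobicyclo[3.3.1]nona-2,6-dien-7-yl trifluoromethanesulfonate | [C@H]12C(OC)=CC(=O)[C@H](C=C(OS(=O)(=O)C(F)(F)F)[C@@]1(C)CCC=C(C)C)C2=O | intermediate
17 | (1R,5S,8S)-2-methoxy-8-methyl-8-(4-methylpent-3-en-1-yl)-7-[(trimethylsilyl)methyl]bicyclo[3.3.1]nona-2,6-diene-4,9-dione | [C@H]12C(OC)=CC(=O)[C@H](C=C(C[Si](C)(C)C)[C@@]1(C)CCC=C(C)C)C2=O | intermediate
18 | (1R,5S,8S)-2-methoxy-8-methyl-7-methylidene-8-(4-methylpent-3-en-1-yl)bicyclo[3.3.1]non-2-ene-4,9-dione | [C@H]12C(OC)=CC(=O)[C@H](CC(=C)[C@@]1(C)CCC=C(C)C)C2=O | intermediate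
19 | 1-bromo-2-methylprop-1-ene | CC(C)=CBr | starting material
20 | (1R,5S,7S,8R)-7-[(9-borabicyclo[3.3.1]nonan-9-yl)methyl]-2-methoxy-8-methyl-8-(4-methylpent-3-en-1-yl)bicyclo[3.3.1]non-2-ene-4,9-dione (CH2B endo, not isolated) | [C@H]12C(OC)=CC(=O)[C@H](C[C@H](CB3C4CCCC3CCC4)[C@@]1(C)CCC=C(C)C)C2=O | intermediate
21 | (1R,5S,7S,8R)-2-methoxy-8-methyl-7-(3-methylbut-2-en-1-yl)-8-(4-methylpent-3-en-1-yl)bicyclo[3.3.1]non-2-ene-4,9-dione | [C@H]12C(OC)=CC(=O)[C@H](C[C@H](CC=C(C)C)[C@@]1(C)CCC=C(C)C)C2=O | intermediate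
22 | prenyl bromide (1-bromo-3-methylbut-2-ene) | CC(C)=CCBr | starting material
23 | (1R,5S,7S,8R)-2-methoxy-8-methyl-5,7-bis(3-methylbut-2-en-1-yl)-8-(4-methylpent-3-en-1-yl)bicyclo[3.3.1]non-2-ene-4,9-dione | [C@H]12C(OC)=CC(=O)[C@](CC=C(C)C)(C[C@H](CC=C(C)C)[C@@]1(C)CCC=C(C)C)C2=O | intermediate
24 | (1R,5R,7S,8R)-2-methoxy-8-methyl-5,7-bis(3-methylbut-2-en-1-yl)-8-(4-methylpent-3-en-1-yl)-3-(trimethylsilyl)bicyclo[3.3.1]non-2-ene-4,9-dione | [C@H]12C(OC)=C([Si](C)(C)C)C(=O)[C@](CC=C(C)C)(C[C@H](CC=C(C)C)[C@@]1(C)CCC=C(C)C)C2=O | intermediate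
25 | (R)-2-methylbutanoic acid | CC[C@@H](C)C(=O)O | starting material
26 | (R)-2-methylbutanoyl chloride | CC[C@@H](C)C(=O)Cl | intermediate
27 | (1R,5R,7S,8R)-2-methoxy-8-methyl-1-[(2R)-2-methylbutanoyl]-5,7-bis(3-methylbut-2-en-1-yl)-8-(4-methylpent-3-en-1-yl)-3-(trimethylsilyl)bicyclo[3.3.1]non-2-ene-4,9-dione | CC[C@@H](C)C(=O)[C@]12C(OC)=C([Si](C)(C)C)C(=O)[C@](CC=C(C)C)(C[C@H](CC=C(C)C)[C@@]1(C)CCC=C(C)C)C2=O | intermediate
28 | (1R,5S,7S,8R)-2-methoxy-8-methyl-1-[(2R)-2-methylbutanoyl]-5,7-bis(3-methylbut-2-en-1-yl)-8-(4-methylpent-3-en-1-yl)bicyclo[3.3.1]non-2-ene-4,9-dione | CC[C@@H](C)C(=O)[C@]12C(OC)=CC(=O)[C@](CC=C(C)C)(C[C@H](CC=C(C)C)[C@@]1(C)CCC=C(C)C)C2=O | intermediate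
29 | (1S,5S,7S,8R)-4-hydroxy-8-methyl-1-[(2R)-2-methylbutanoyl]-5,7-bis(3-methylbut-2-en-1-yl)-8-(4-methylpent-3-en-1-yl)bicyclo[3.3.1]non-3-ene-2,9-dione | CC[C@@H](C)C(=O)[C@]12C(=O)C=C(O)[C@](CC=C(C)C)(C[C@H](CC=C(C)C)[C@@]1(C)CCC=C(C)C)C2=O | target

**Step count**

Total: 19 steps. Longest linear sequence: 17 steps (1 → 29 through steps 1–5, 7–15 and 17–19; steps 6 and 16 are side branches).

**Steps most likely to fail**

Step 7. The strongly basic dianion may eliminate HI from the homoallylic iodide, or react so slowly at the already substituted C8 that O- and C6-alkylation take over. Fallback (sets out from 2, returns at 13): the two C8 alkylations are moved in front of the ring opening and the sulfone is left out. Acid 2 would be converted with i-BuOCOCl/N-methylmorpholine into the mixed anhydride isobutyl carbonic 2-(2,6-dimethoxycyclohexa-2,5-dien-1-yl)acetic anhydride F1 and then with CH2N2 into 1-diazo-3-(2,6-dimethoxycyclohexa-2,5-dien-1-yl)propan-2-one F2. The catalyst from (CuOTf)2·C6H6 and chiral 2,2′-(propane-2,2-diyl)bis[4-isopropyl-4,5-dihydrooxazole] (the enantiomer leading to F3, chosen by trial) in dry toluene should give the sulfone-free analogue of 7, (1R,5R,6S,9R)-2,9-dimethoxytricyclo[3.3.1.0(6,9)]non-2-en-7-one F3, which is isolated. In it C6 is a cyclopropane carbon and cannot be enolised, so LiN(i-Pr)2/MeI should give its 8-methyl derivative F4 and LiN(i-Pr)2/DMPU/11 its 8-methyl-8-(4-methylpent-3-en-1-yl) derivative F5, through a simple unchelated cyclopentanone enolate attacked on the face away from ring A (homoprenyl anti to C2, as in 12). Acid-mediated hydrolytic opening of the C6–C9 bond (CF3CO2H, wet CH2Cl2, −20 °C, short contact) should then give 13.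

Step 10. Hydrogen abstraction from the allylic CH2 groups of the homoprenyl chain, or attack of the peroxide anion on the enol triflate, may compete with oxidation at C4. Fallback (sets out from 8, returns at 16): the oxidation is done before any side-chain alkene exists. 8 would be oxidised with CrO3/3,5-dimethylpyrazole (CH2Cl2, −20 °C) to (1R,5S)-2-methoxy-6-(phenylsulfonyl)bicyclo[3.3.1]non-2-ene-4,7,9-trione F6. The dianion conditions of steps 5 and 7 should then give its 8-methyl derivative F7 and its 8-methyl-8-(4-methylpent-3-en-1-yl) derivative F8, and SmI2 the sulfone-free (1R,5S,8S)-2-methoxy-8-methyl-8-(4-methylpent-3-en-1-yl)bicyclo[3.3.1]non-2-ene-4,7,9-trione F9. KN(SiMe3)2/PhNTf2 should then give 16, since the ordinary C6–H is removed faster than the bridgehead C5–H.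

Step 17. Attack of the congested C1 carbanion on the branched acid chloride may be slow enough for the amide base to turn the chloride into its ketene, so that the acyl group arrives with a scrambled α-centre or not at all. Fallback (sets out from 26 and 24, returns at 27): 26 would be reduced with LiAlH(O-t-Bu)3 (THF, −78 °C) to (R)-2-methylbutanal F10. The lithiated bridgehead of 24 should add to this smaller, more electrophilic partner to give the carbinol (1S,5R,7S,8R)-1-[(2R)-1-hydroxy-2-methylbutyl]-2-methoxy-8-methyl-5,7-bis(3-methylbut-2-en-1-yl)-8-(4-methylpent-3-en-1-yl)-3-(trimethylsilyl)bicyclo[3.3.1]non-2-ene-4,9-dione F11 (either carbinol epimer). Dess–Martin periodinane (CH2Cl2, NaHCO3) should oxidise it to 27 without base.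

**Further compounds**

F1 | step 7 | isobutyl carbonic 2-(2,6-dimethoxycyclohexa-2,5-dien-1-yl)acetic anhydride | COC1=CCC=C(OC)C1CC(=O)OC(=O)OCC(C)C
F2 | step 7 | 1-diazo-3-(2,6-dimethoxycyclohexa-2,5-dien-1-yl)propan-2-one | COC1=CCC=C(OC)C1CC(=O)C=[N+]=[N-]
F3 | step 7 | (1R,5R,6S,9R)-2,9-dimethoxytricyclo[3.3.1.0(6,9)]non-2-en-7-one | CO[C@@]12[C@H]3C(OC)=CC[C@@H]1[C@@H]2C(=O)C3
F4 | step 7 | 8-methyl derivative of F3 (C8 epimers) | CO[C@@]12[C@H]3C(OC)=CC[C@@H]1[C@@H]2C(=O)C3C
F5 | step 7 | 8-methyl-8-(4-methylpent-3-en-1-yl) derivative of F3 (homoprenyl anti to C2) | CO[C@@]12[C@H]3C(OC)=CC[C@@H]1[C@@H]2C(=O)[C@@]3(C)CCC=C(C)C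
F6 | step 10 | (1R,5S)-2-methoxy-6-(phenylsulfonyl)bicyclo[3.3.1]non-2-ene-4,7,9-trione (C6 epimers) | [C@H]12C(OC)=CC(=O)[C@H](C(C(=O)C1)S(=O)(=O)c3ccccc3)C2=O
F7 | step 10 | 8-methyl derivative of F6 (C6 and C8 epimers) | [C@H]12C(OC)=CC(=O)[C@H](C(C(=O)C1C)S(=O)(=O)c3ccccc3)C2=O
F8 | step 10 | 8-methyl-8-(4-methylpent-3-en-1-yl) derivative of F6 (homoprenyl anti to C2) | [C@H]12C(OC)=CC(=O)[C@H](C(C(=O)[C@@]1(C)CCC=C(C)C)S(=O)(=O)c3ccccc3)C2=O
F9 | step 10 | (1R,5S,8S)-2-methoxy-8-methyl-8-(4-methylpent-3-en-1-yl)bicyclo[3.3.1]non-2-ene-4,7,9-trione | [C@H]12C(OC)=CC(=O)[C@H](CC(=O)[C@@]1(C)CCC=C(C)C)C2=O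
F10 | step 17 | (R)-2-methylbutanal | CC[C@@H](C)C=O
F11 | step 17 | (1S,5R,7S,8R)-1-[(2R)-1-hydroxy-2-methylbutyl]-2-methoxy-8-methyl-5,7-bis(3-methylbut-2-en-1-yl)-8-(4-methylpent-3-en-1-yl)-3-(trimethylsilyl)bicyclo[3.3.1]non-2-ene-4,9-dione | CC[C@@H](C)C(O)[C@]12C(OC)=C([Si](C)(C)C)C(=O)[C@](CC=C(C)C)(C[C@H](CC=C(C)C)[C@@]1(C)CCC=C(C)C)C2=O
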